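## Analysis of the target

2,3,4,7-Tetrabromo-1H-indole is a flat, fully aromatic bicycle: a pyrrole ring (N1, C2, C3, C3a, C7a) fused to a benzene ring (C3a, C4, C5, C6, C7, C7a). It has no stereocentre, so the whole problem is the placing of four bromines around a free N–H. Two bromines sit on the pyrrole ring (C2, C3) and two on the benzene ring at C4 and C7, the positions that flank the ring fusion; only C5–H and C6–H remain. The 4,7-pattern cannot be reached by brominating an indole, because electrophiles go to C3, then C2, then C5/C6. Those two bromines must therefore come with the arene, and the pyrrole ring has to be annulated onto a 1,2,3,4-tetrasubstituted benzene. The C2 and C3 bromines of an N–H indole are labile towards acid and light, and all four C–Br bonds are open to halogen–metal exchange, zerovalent palladium and hydrogenolysis, which limits what can be done late in the route. The C2 bromine is the hardest to place by substitution, since C2 is not the innately reactive carbon of an N–H indole. The plan rests on one feature: C2 carries both N1 and a bromine and is doubly bonded to C3, which is the oxidation level of the terminal carbon of a 1,1-dibromoalkene. N1–C2 can therefore be made by exchanging one geminal vinylic bromine for nitrogen while the other stays as the C2 bromine, and C3 is left free for a final, innately selective bromination.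

## Retrosynthetic reasoning

**C3–Br.** The C3–Br bond of 14 is cut first, giving 2,4,7-tribromo-1H-indole 13. C3 is the one position where electrophilic substitution of an indole is reliable, and in 13 it is the only unsubstituted pyrrole carbon. Placing this bromine last means the most labile compound is made only at the end. The forward reaction has to stop after one bromination.

**N1–C2 (key disconnection).** Cutting N1–C2 of 13 leads to the aniline 10, in which C2 is the CBr2 terminus of a 1,1-dibromoalkene. This cut is preferred to C3–C3a or N1–C7a, which would require a new bond to an aromatic carbon lying next to a bromine. Here the aromatic C–N bond already exists and the C2 bromine comes with the ring closure. The forward reaction has to replace only the vinylic bromine cis to the arene, with formal loss of that bromine and one N–H hydrogen. It is expected to run through the copper amide 11 and the cupracycle 12, and it must leave the other vinylic bromine and both aryl bromides alone.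

**N–H unmasking.** The amine 10 is traced back to its trifluoroacetamide 9. The free amine is not taken through the olefination, where halophosphonium species could attack nitrogen. The mask must come off under conditions that do not touch the dibromoalkene.

**C2=C3.** The double bond between the benzylic carbon (future C3) and the CBr2 carbon (future C2) of 9 is cut to the aldehyde 6 and carbon tetrabromide 7, joined through the ylide 8. This makes C2 with both bromines in one operation from a one-carbon reagent, and no alkene geometry is at stake.

**N-acylation.** The amide 6 comes from the amino aldehyde 5 by acylation on nitrogen.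

**C–N at the future C7a.** The amino group of 5 is disconnected to the fluoride 4. The formyl group that is needed anyway activates the ortho C–F bond for addition–elimination. The forward reaction has to displace fluoride and spare the bromide on the other side of the formyl group.

**Formyl C–C bond.** The aldehyde 4 is cut between the ring and the formyl carbon to 1,4-dibromo-2-fluorobenzene 1 and N,N-dimethylformamide 2, joined through the aryllithium 3. The two para-related bromines of 1 become C4–Br and C7–Br. The C–H between fluorine and bromine is the most acidic, so deprotonation there sets the 1,2,3,4-pattern with no isomer problem.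

## Alternatives that were turned down

**Alternative 1: benzene ring by cyclotrimerisation.**
- Disconnection: C3a–C7a, C4–C5 and C6–C7, so the benzene ring itself is built.
- Key step: the tethered ynamide diyne 4-methyl-N-[4-(trimethylsilyl)but-3-yn-1-yl]-N-[(trimethylsilyl)ethynyl]benzenesulfonamide A1 and acetylene A2 are joined in a rhodium-catalysed [2+2+2] cyclotrimerisation to 1-tosyl-4,7-bis(trimethylsilyl)indoline A3. The silyl groups mark C4 and C7 for later ipso-bromodesilylation.
- For: three C–C bonds and both rings form in one step, and the 4,7-pattern is fixed by the alkyne termini. On skeletal bond formation it is clearly stronger than the chosen key step, which forms one ring bond.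
- Against: a para-dibrominated benzene ring is a commodity, so building it buys little. A1 needs several steps, including an ynamide synthesis. Silyl-capped alkynes are sluggish partners and A2 can trimerise with itself. After A3 none of the four bromines is in place: two bromodesilylations, detosylation, dehydrogenation of the indoline and both pyrrole brominations remain, C2 by substitution.
- Comparison: a route well into double figures, against seven steps. The chosen route starts from 1 with both benzo bromines present and has its key step deliver the C2 bromine.

**Alternative 2: aryne annulation.**
- Disconnection: N1–C7a and C3–C3a.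
- Key step: fluoride releases 3,6-dibromobenzyne A5 from 3,6-dibromo-2-(trimethylsilyl)phenyl trifluoromethanesulfonate A4. The carbamate nitrogen of methyl 2-[(tert-butoxycarbonyl)amino]acrylate A6 adds, and the aryl anion closes onto the acrylate methylene to give racemic methyl 1-(tert-butoxycarbonyl)-4,7-dibromoindoline-2-carboxylate A7.
- For: convergent and metal-free, with two bonds and one ring formed in one step. Because A5 is symmetric, both orientations of addition give the same product, so on regiochemistry it is as clean as the chosen route.
- Against: A4 is not a catalogue compound, and its ortho-silylation chemistry has to be carried out beside two aryl bromides. The aryl anion formed after N-addition has a bromide ortho to it and can expel it instead of cyclising. A7 is at the wrong oxidation level and carries a carboxylate on C2 and a stereocentre that must be destroyed. Deprotection, dehydrogenation, hydrolysis and decarboxylation are needed before either pyrrole bromine can be introduced.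
- Comparison: about nine steps, and the C2 bromine still has to be placed on a finished indole. The chosen route is linear but introduces no atom that must later be removed from the ring.

**Alternative 3: nitrene C–H insertion (Hemetsberger–Knittel).**
- Disconnection: N1–C7a.
- Key step: 2,5-dibromobenzaldehyde A8 is condensed with an azidoacetic ester to ethyl (2Z)-2-azido-3-(2,5-dibromophenyl)acrylate A9. Thermolysis gives a vinyl nitrene (via the 2H-azirine) that inserts into the only free ortho C–H to give ethyl 4,7-dibromo-1H-indole-2-carboxylate A10.
- For: two steps from a commercial aldehyde to the 4,7-dibromoindole nucleus, no metal near the aryl bromides, and no regiochemical choice. It reaches the ring system faster than the chosen route (two steps against six), and its total of about five steps is shorter.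
- Against: C2 ends up with an ester where the bromine is needed. Saponification and thermal decarboxylation to 4,7-dibromo-1H-indole A11 are conditions under which aryl bromides tend to be reduced or coupled. Both pyrrole bromines must then go on by substitution, and the second, at C2 of an N–H indole, is the less clean one. The condensation is sensitive to ortho substitution, and the azide thermolysis is a hazard on scale.
- Comparison: the chosen strategy is longer, but its ring closure puts the correct atom on C2, and the only substitution on the finished indole is the easy one at C3. The uncertainty is concentrated in one ring closure that has close precedent.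

Key step: step 6

## Route

Assumption: the copper species 11 and 12 are drawn without ancillary ligands and stand for the two organocopper stages of the catalytic cycle.

Step 1
Reactants: 1 1,4-dibromo-2-fluorobenzene; 2 N,N-dimethylformamide
Product: 4 3,6-dibromo-2-fluorobenzaldehyde, via (3,6-dibromo-2-fluorophenyl)lithium 3 (not isolated)
Conditions: LiN(iPr)2 (1.1 equiv), THF, −78 °C; DMF (2), −78 °C; 1 M HCl
Reagents that add atoms: N,N-dimethylformamide (2), CN(C)C=O
Why: Directed ortho-lithiation followed by formylation: the C–H between fluorine and bromine of 1 is the most acidic, so the lithium amide should remove it selectively to give 3, which is kept at −78 °C to suppress aryne formation and halogen migration. A lithium amide does not exchange aryl bromides, so formyl transfer from 2 and acidic work-up should give 4 with both bromines in place.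

Step 2
Reactants: 4 3,6-dibromo-2-fluorobenzaldehyde
Product: 5 2-amino-3,6-dibromobenzaldehyde
Conditions: NH3 (28% aq., excess), DMSO, 60–70 °C, sealed vessel; then 1 M HCl, THF, rt
Reagents that add atoms: ammonia, N
Why: Nucleophilic aromatic substitution by addition–elimination, activated by the ortho formyl group; fluoride should be displaced much faster than the bromide on the other side of the formyl group, because the rate-limiting addition is fastest at the carbon bearing fluorine. Reversible condensation of ammonia at the formyl group is undone by the acidic work-up, and the amino group of 5 is flanked and deactivated enough to make self-condensation slow.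

Step 3
Reactants: 5 2-amino-3,6-dibromobenzaldehyde
Product: 6 N-(3,6-dibromo-2-formylphenyl)-2,2,2-trifluoroacetamide
Conditions: (CF3CO)2O, pyridine, CH2Cl2, 0 °C → rt
Reagents that add atoms: trifluoroacetic anhydride, O=C(OC(=O)C(F)(F)F)C(F)(F)F
Why: N-Acylation of a hindered, weakly nucleophilic aniline with a highly reactive anhydride. The trifluoroacetamide shields nitrogen from phosphorus electrophiles in step 4 and is removable with mild base.

Step 4
Reactants: 6 N-(3,6-dibromo-2-formylphenyl)-2,2,2-trifluoroacetamide; 7 carbon tetrabromide
Product: 9 N-[3,6-dibromo-2-(2,2-dibromoethenyl)phenyl]-2,2,2-trifluoroacetamide, via (dibromomethylidene)triphenylphosphorane 8 (not isolated)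
Conditions: CBr4 (7), PPh3, Zn dust, CH2Cl2, rt; then 6, 0 °C → rt
Reagents that add atoms: carbon tetrabromide (7), BrC(Br)(Br)Br
Why: Ramirez (Corey–Fuchs) dibromo-olefination: the ylide 8 undergoes a Wittig reaction with the formyl group of 6. Zinc reduces the bromophosphonium by-product, so no halogenating phosphorus species is left to activate the amide, and the weakly basic ylide should not deprotonate the N–H. The new carbon carries two identical bromines, so no alkene geometry arises.

Step 5
Reactants: 9 N-[3,6-dibromo-2-(2,2-dibromoethenyl)phenyl]-2,2,2-trifluoroacetamide
Product: 10 3,6-dibromo-2-(2,2-dibromoethenyl)aniline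
Conditions: K2CO3 (2 equiv), MeOH/H2O (4:1), rt → 40 °C
Reagents that add atoms: none
Why: Basic hydrolysis of a trifluoroacetanilide, which proceeds at or near room temperature with carbonate; the 1,1-dibromoalkene and the aryl bromides should be inert under these conditions.

Step 6
Reactants: 10 3,6-dibromo-2-(2,2-dibromoethenyl)aniline
Product: 13 2,4,7-tribromo-1H-indole, via copper amide of the aniline 11 (not isolated), via six-membered bromocupracycle 12 (not isolated)
Conditions: CuI (10 mol%), K3PO4 (2 equiv), THF, 80 °C, sealed tube, argon, dark
Reagents that add atoms: none
Why: The electron-poor N–H of 10 is deprotonated at the metal with K3PO4 to give the monovalent copper amide 11. This holds copper next to the vinylic C–Br bond cis to the arene, and oxidative addition into that bond should give the trivalent copper metallacycle 12 (ring atoms Cu, N, C7a, C3a, C3, C2). Reductive elimination from 12 forms N1–C2, contracts the six-membered metallacycle to the five-membered pyrrole ring and releases monovalent copper, while the second geminal bromine never leaves C2. The closest known reaction type is the copper-catalysed intramolecular Ullmann–Goldberg N-vinylation of 2-(2,2-dibromovinyl)anilines, with the corresponding O- and S-closures of phenols and thiophenols, giving 2-bromo benzo-fused heterocycles. The closure is formally 5-endo-trig at nitrogen, but because the bond is made by reductive elimination from a metallacycle the usual stereoelectronic bar to that mode does not apply. No stereocentre is formed. The step needs chemoselectivity among the four C–Br bonds of 10: only the cis vinylic bromine can be reached by copper-bound nitrogen, the trans vinylic bromine is geometrically out of reach, and the aryl bromides could react only by intermolecular Ullmann coupling, which should be slow without a ligand at 80 °C. The N–H of 13 is flanked by the C2 and C7 bromines, which should protect the product from N-arylation by a second molecule.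

Step 7
Reactants: 13 2,4,7-tribromo-1H-indole
Product: 14 2,3,4,7-tetrabromo-1H-indole
Conditions: NBS (1.0 equiv), DMF, 0 °C, dark; aq. NaHCO3 work-up
Reagents that add atoms: N-bromosuccinimide, BrN1C(=O)CCC1=O
Why: Electrophilic aromatic substitution at C3, the only unsubstituted pyrrole carbon and the most nucleophilic position of 13. The two benzo C–H positions are deactivated by three bromines, and one equivalent of reagent at 0 °C should stop at monobromination because the product has no pyrrole C–H left.

## Compound list

1 | 1,4-dibromo-2-fluorobenzene | Fc1cc(Br)ccc1Br | starting material
2 | N,N-dimethylformamide | CN(C)C=O | starting material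
3 | (3,6-dibromo-2-fluorophenyl)lithium | [Li]c1c(F)c(Br)ccc1Br | intermediate (not isolated)
4 | 3,6-dibromo-2-fluorobenzaldehyde | O=Cc1c(F)c(Br)ccc1Br | intermediate
5 | 2-amino-3,6-dibromobenzaldehyde | Nc1c(Br)ccc(Br)c1C=O | intermediate
6 | N-(3,6-dibromo-2-formylphenyl)-2,2,2-trifluoroacetamide | O=Cc1c(Br)ccc(Br)c1NC(=O)C(F)(F)F | intermediate
7 | carbon tetrabromide | BrC(Br)(Br)Br | starting material
8 | (dibromomethylidene)triphenylphosphorane | BrC(Br)=P(c1ccccc1)(c1ccccc1)c1ccccc1 | intermediate (not isolated)
9 | N-[3,6-dibromo-2-(2,2-dibromoethenyl)phenyl]-2,2,2-trifluoroacetamide | FC(F)(F)C(=O)Nc1c(Br)ccc(Br)c1C=C(Br)Br | intermediate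
10 | 3,6-dibromo-2-(2,2-dibromoethenyl)aniline | Nc1c(Br)ccc(Br)c1C=C(Br)Br | intermediate
11 | monovalent copper amide of 10, copper on nitrogen (ancillary ligands omitted) | [Cu]Nc1c(Br)ccc(Br)c1C=C(Br)Br | intermediate (not isolated)
12 | six-membered trivalent copper metallacycle, bromo-copper bridging nitrogen and the former cis vinylic carbon, which keeps one bromine (ancillary ligands omitted) | Br[Cu]1Nc2c(Br)ccc(Br)c2C=C1Br | intermediate (not isolated)
13 | 2,4,7-tribromo-1H-indole | Brc1cc2c(Br)ccc(Br)c2[nH]1 | intermediate
14 | 2,3,4,7-tetrabromo-1H-indole | Brc1[nH]c2c(Br)ccc(Br)c2c1Br | target

## Step count and least certain steps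

Total step count: 7. Longest linear sequence: 7 steps, from 1 to 14; the route is fully linear.

**Step 6 (key step).** The most likely failure is incomplete ring closure: the doubly ortho-substituted, electron-poor nitrogen may bind copper poorly. Forcing the reaction could then bring on intermolecular C–N coupling at the aryl bromides or base-induced loss of HBr from the dibromoalkene. The fallback sets out from 10 and returns at 13 by a copper-free, anionic closure. Nitrogen is sulfonylated (MsCl, pyridine, DMAP, CH2Cl2) to N-[3,6-dibromo-2-(2,2-dibromoethenyl)phenyl]methanesulfonamide F1. Cs2CO3 in DMF at 60–80 °C should then eliminate HBr to N-[3,6-dibromo-2-(bromoethynyl)phenyl]methanesulfonamide F2, which is not isolated. The sulfonamide anion adds 5-endo-dig to the bromine-bearing alkyne carbon of F2 to give 2,4,7-tribromo-1-(methylsulfonyl)-1H-indole F3. Methanolysis of the sulfonyl group (Cs2CO3, THF/MeOH, rt) should release 13.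

**Step 2.** The most likely failure is condensation at the formyl group outrunning substitution, by aminal and imine formation with ammonia or by self-condensation of the amino aldehyde as it forms. Partial displacement of the C6 bromide is possible if the temperature has to be raised. The fallback sets out from 4 and returns at 5 with azide as a non-basic ammonia surrogate. NaN3 in DMSO at rt–40 °C (kept below 50 °C to avoid cyclisation onto the formyl group) should give 2-azido-3,6-dibromobenzaldehyde F4. Reduction of the azide with propane-1,3-dithiol and Et3N in MeOH at rt, which leaves the formyl group and the aryl bromides alone, should give 5.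

**Step 4.** The most likely failure is a slow Wittig addition to a formyl group flanked on both sides, together with activation of the amide by halophosphonium species if their reduction by zinc lags. The fallback sets out from 5 and returns at 10, avoiding phosphorus and the nitrogen mask altogether. Hydrazine hydrate in EtOH at rt should convert 5 into its hydrazone, 3,6-dibromo-2-[(E)-hydrazinylidenemethyl]aniline F5. Copper-catalysed olefination of F5 with 7 (CuCl 10 mol%, aq. NH3, DMSO, rt) should give 10 directly with loss of dinitrogen. Steps 3 and 5 are then not needed.

**Step 5.** The most likely failure is slow hydrolysis of the deprotonated amide, with uncontrolled attack of the amide anion on the neighbouring dibromoalkene or dehydrobromination on warming. The fallback sets out from 9 and returns at 13 by closing the ring before unmasking. Goldberg-type intramolecular N-vinylation of the amide (CuI 10 mol%, N,N'-dimethylethylenediamine 20 mol%, K3PO4, toluene, 80 °C) should give 2,2,2-trifluoro-1-(2,4,7-tribromo-1H-indol-1-yl)ethan-1-one F6. The labile N-acyl group of F6 is then removed by methanolysis (K2CO3 cat., MeOH, rt) to give 13.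

## Further compounds

F1 | step 6 | N-[3,6-dibromo-2-(2,2-dibromoethenyl)phenyl]methanesulfonamide | CS(=O)(=O)Nc1c(Br)ccc(Br)c1C=C(Br)Br
F2 | step 6 | N-[3,6-dibromo-2-(bromoethynyl)phenyl]methanesulfonamide | CS(=O)(=O)Nc1c(Br)ccc(Br)c1C#CBr
F3 | step 6 | 2,4,7-tribromo-1-(methylsulfonyl)-1H-indole | CS(=O)(=O)n1c(Br)cc2c(Br)ccc(Br)c21
F4 | step 2 | 2-azido-3,6-dibromobenzaldehyde | [N-]=[N+]=Nc1c(Br)ccc(Br)c1C=O
F5 | step 4 | 3,6-dibromo-2-[(E)-hydrazinylidenemethyl]aniline | N/N=C/c1c(Br)ccc(Br)c1N
F6 | step 5 | 2,2,2-trifluoro-1-(2,4,7-tribromo-1H-indol-1-yl)ethan-1-one | O=C(n1c(Br)cc2c(Br)ccc(Br)c21)C(F)(F)F
A1 | alternative 1 | 4-methyl-N-[4-(trimethylsilyl)but-3-yn-1-yl]-N-[(trimethylsilyl)ethynyl]benzenesulfonamide | C[Si](C)(C)C#CCCN(C#C[Si](C)(C)C)S(=O)(=O)c1ccc(C)cc1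
A2 | alternative 1 | acetylene | C#C
A3 | alternative 1 | 1-tosyl-4,7-bis(trimethylsilyl)indoline | C[Si](C)(C)c1ccc([Si](C)(C)C)c2c1CCN2S(=O)(=O)c1ccc(C)cc1
A4 | alternative 2 | 3,6-dibromo-2-(trimethylsilyl)phenyl trifluoromethanesulfonate | C[Si](C)(C)c1c(Br)ccc(Br)c1OS(=O)(=O)C(F)(F)F
A5 | alternative 2 | 3,6-dibromobenzyne | BrC1=CC=C(Br)C#C1
A6 | alternative 2 | methyl 2-[(tert-butoxycarbonyl)amino]acrylate | C=C(NC(=O)OC(C)(C)C)C(=O)OC
A7 | alternative 2 | methyl 1-(tert-butoxycarbonyl)-4,7-dibromoindoline-2-carboxylate (racemic) | COC(=O)C1Cc2c(Br)ccc(Br)c2N1C(=O)OC(C)(C)C
A8 | alternative 3 | 2,5-dibromobenzaldehyde | O=Cc1cc(Br)ccc1Br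
A9 | alternative 3 | ethyl (2Z)-2-azido-3-(2,5-dibromophenyl)acrylate | CCOC(=O)/C(N=[N+]=[N-])=C/c1cc(Br)ccc1Br
A10 | alternative 3 | ethyl 4,7-dibromo-1H-indole-2-carboxylate | CCOC(=O)c1cc2c(Br)ccc(Br)c2[nH]1
A11 | alternative 3 | 4,7-dibromo-1H-indole | Brc1ccc(Br)c2[nH]ccc12
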